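**Assumptions (one line each):**
- The lavandulyl stereocentre is too remote to bias the C2 oxa-Michael closure, so both C2 epimers form and the (2S) epimer is isolated by chromatography; the other epimer is recycled through the chalcone.
- In 9 the hindered, H-bonded 2'-OH stays free when MOMCl is limited to 2 equiv, so MOM goes on the 4'- and 6'-OH groups.

**Retrosynthesis**
1. Sophoraflavanone G comes from the tetra-MOM flavanone, whose C-ring closes last by oxa-Michael addition of a 2'-OH chalcone (this sets C2).
2. The chalcone comes from Claisen–Schmidt condensation of a 3'-lavandulyl-2'-hydroxy-4',6'-bis-MOM-acetophenone with 2,4-bis-MOM-benzaldehyde (the B-ring enters here).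
3. The A-ring C8–CH2 bond is the key bond: a photochemical decarboxylative radical coupling of phloroacetophenone (phenolate) with the N-acyloxyphthalimide ester of (3R)-6-methyl-3-isopropenylhept-5-enoic acid.
4. That acid comes from (R)-limonene by epoxidation, periodate ring cleavage, Pinnick oxidation, and conversion of the methyl ketone to the prenyl alkene. The only stereocentre, C3, comes from limonene and is never touched.

---

**Step 1**
Reactants: 1 (R)-(+)-limonene
Product: 2 (4R)-limonene 1,2-epoxide (C1/C2 diastereomer mixture)
Conditions: mCPBA (1.0 equiv), NaHCO3, CH2Cl2, 0 °C, 2 h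
Reagents that add atoms: mCPBA, OOC(=O)c1cccc(Cl)c1
Why: Prilezhaev epoxidation occurs at the more electron-rich trisubstituted ring alkene rather than the isopropenyl group; C4 is untouched.

**Step 2**
Reactants: 2
Product: 3 (3R)-6-oxo-3-(prop-1-en-2-yl)heptanal
Conditions: H5IO6 (1.2 equiv), THF/H2O, 0 °C to rt, 2 h
Reagents that add atoms: periodic acid, O=I(O)(O)(O)(O)O
Why: Periodic acid hydrolyses the epoxide to the diol and cleaves it (Malaprade-type) to the methyl ketone and aldehyde. C4 is β to the aldehyde and γ to the ketone, so it cannot epimerise.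

**Step 3**
Reactants: 3
Product: 4 (3R)-6-oxo-3-(prop-1-en-2-yl)heptanoic acid
Conditions: NaClO2, NaH2PO4, 2-methyl-2-butene, t-BuOH/H2O, rt, 3 h
Reagents that add atoms: sodium chlorite, [Na+].[O-]Cl=O
Why: Pinnick oxidation is chemoselective for the aldehyde, and the scavenger protects the alkene.

**Step 4**
Reactants: 4
Product: 5 (3R)-6-hydroxy-6-methyl-3-(prop-1-en-2-yl)heptanoic acid
Conditions: MeMgBr (3.5 equiv), THF, −20 °C to 0 °C, 3 h; then aq. NH4Cl
Reagents that add atoms: MeMgBr, C[Mg]Br
Why: The carboxylate is protected as its Mg salt, so the Grignard adds only to the ketone to give the tertiary carbinol, the precursor of the gem-dimethyl alkene.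

**Step 5**
Reactants: 5
Product: 6 1,3-dioxoisoindolin-2-yl (3R)-6-hydroxy-6-methyl-3-(prop-1-en-2-yl)heptanoate
Conditions: N-hydroxyphthalimide (1.1 equiv), DIC, DMAP (cat.), CH2Cl2, rt, 4 h
Reagents that add atoms: N-hydroxyphthalimide, O=C1c2ccccc2C(=O)N1O
Why: Steglich-type esterification gives the redox-active ester, and the hindered tertiary alcohol is not acylated. The acid is masked before dehydration so it does not interfere.

**Step 6**
Reactants: 6
Product: 7 1,3-dioxoisoindolin-2-yl (3R)-6-methyl-3-(prop-1-en-2-yl)hept-5-enoate
Conditions: Martin sulfurane (1.3 equiv), CH2Cl2, 0 °C to rt, 2 h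
Reagents that add atoms: none
Why: Neutral, E1-like dehydration of the tertiary alcohol favours the trisubstituted (Zaitsev) prenyl alkene over the 1,1-disubstituted isomer; the minor isomer is removed on AgNO3-silica. The isopropenyl group and the stereocentre are unaffected.

**Step 7**
Reactants: 7 (1.0 equiv); 8 2,4,6-trihydroxyacetophenone, CC(=O)c1c(O)cc(O)cc1O (3.0 equiv)
Product: 9 1-{2,4,6-trihydroxy-3-[(2R)-5-methyl-2-(prop-1-en-2-yl)hex-4-en-1-yl]phenyl}ethan-1-one
Conditions: Cs2CO3 (3 equiv), DMSO (0.1 M), 440 nm LEDs, 25 °C, N2, 18 h
Reagents that add atoms: none (CO2 and phthalimide anion are lost)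
Why: Cs2CO3 deprotonates 8 to a phenolate that forms an electron donor–acceptor complex with the redox-active ester. Blue light drives electron transfer, fragmentation gives CO2, phthalimide and the primary radical, and this radical couples with the phenoxyl radical at the free carbon ortho to the phenoxide (C3'). Both ring positions C3' and C5' are equivalent, so excess 8 suppresses dialkylation.
Proposed new method: Mechanistic reasoning: excited-state or EDA-complex SET gives a persistent acylphloroglucinol phenoxyl radical and a transient primary alkyl radical, which undergo radical–radical C–C coupling ortho to oxygen, then tautomerise to the arene. The radical is β to the stereocentre, so C3 is not epimerised. Homoallyl 3-exo closure or 1,2-vinyl shift (about 10^4–10^5 s^-1) should be outcompeted by in-cage and persistent-radical coupling. Closest known reaction type: photoinduced EDA-complex decarboxylative alkylation with N-acyloxyphthalimides plus phenolate/naphtholate ortho-alkylation. It has not been shown on an unactivated β-vinyl primary radical with an acylphloroglucinol.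

**Step 8**
Reactants: 10 2,4-dihydroxybenzaldehyde
Product: 11 2,4-bis(methoxymethoxy)benzaldehyde
Conditions: MOMCl (2.4 equiv), DIPEA, CH2Cl2, 0 °C to rt, 6 h
Reagents that add atoms: chloromethyl methyl ether, ClCOC
Why: Williamson-type O-alkylation protects both phenols.

**Step 9**
Reactants: 9
Product: 12 1-{2-hydroxy-4,6-bis(methoxymethoxy)-3-[(2R)-5-methyl-2-(prop-1-en-2-yl)hex-4-en-1-yl]phenyl}ethan-1-one
Conditions: MOMCl (2.2 equiv), K2CO3, acetone, rt, 8 h
Reagents that add atoms: chloromethyl methyl ether, ClCOC
Why: The H-bonded 2'-OH, flanked by the lavandulyl group, stays free, which forces later ring closure through the O that becomes O1 (C8 regiochemistry). The 4'- and 6'-OH groups are protected.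

**Step 10**
Reactants: 12; 11
Product: 13 chalcone, (E)-1-{2-hydroxy-4,6-bis(MOM-oxy)-3-lavandulylphenyl}-3-[2,4-bis(MOM-oxy)phenyl]prop-2-en-1-one
Conditions: KOH, EtOH/H2O, rt, 48 h
Reagents that add atoms: none (water is lost)
Why: Claisen–Schmidt aldol condensation. The stereocentre is not α to a carbonyl, so nothing epimerises.

**Step 11**
Reactants: 13
Product: 14 (2S)-2-[2,4-bis(methoxymethoxy)phenyl]-5,7-bis(methoxymethoxy)-8-[(2R)-5-methyl-2-(prop-1-en-2-yl)hex-4-en-1-yl]chroman-4-one
Conditions: NaOAc, EtOH, 80 °C, 24 h; then separation of the C2 epimers by silica/preparative HPLC; the (2R) epimer and residual chalcone are recycled by resubjecting to the same conditions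
Reagents that add atoms: none
Why: Reversible intramolecular oxa-Michael addition through the only free ortho OH closes the six-membered ring at the lavandulyl-flanked oxygen. C2 is set by thermodynamic closure to both epimers, and the (2S,2''R) diastereomer is isolated with no chiral catalyst or reagent.

**Step 12**
Reactants: 14
Product: 15 sophoraflavanone G
Conditions: ZnBr2 (5 equiv), n-PrSH (5 equiv), CH2Cl2, 0 °C to rt, 1 h
Reagents that add atoms: none
Why: Lewis-acid thiol cleavage removes the four aryl MOM ethers under mild, non-basic conditions. C2 does not epimerise (that needs base), and the three alkenes and the ketone survive.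

---

**Compound list**
1 | (R)-(+)-limonene | C=C(C)[C@@H]1CCC(C)=CC1 | starting material
2 | (4R)-limonene 1,2-epoxide | C=C(C)[C@@H]1CCC2(C)OC2C1 | intermediate
3 | (3R)-6-oxo-3-(prop-1-en-2-yl)heptanal | C=C(C)[C@H](CCC(C)=O)CC=O | intermediate
4 | (3R)-6-oxo-3-(prop-1-en-2-yl)heptanoic acid | C=C(C)[C@H](CCC(C)=O)CC(=O)O | intermediate
5 | (3R)-6-hydroxy-6-methyl-3-(prop-1-en-2-yl)heptanoic acid | C=C(C)[C@H](CCC(C)(C)O)CC(=O)O | intermediate
6 | NHPI ester of 5 | C=C(C)[C@H](CCC(C)(C)O)CC(=O)ON1C(=O)c2ccccc2C1=O | intermediate
7 | NHPI ester of (3R)-6-methyl-3-isopropenylhept-5-enoic acid | C=C(C)[C@H](CC=C(C)C)CC(=O)ON1C(=O)c2ccccc2C1=O | intermediate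
8 | 2,4,6-trihydroxyacetophenone | CC(=O)c1c(O)cc(O)cc1O | starting material
9 | 3'-lavandulyl-2',4',6'-trihydroxyacetophenone | C=C(C)[C@H](CC=C(C)C)Cc1c(O)c(C(C)=O)c(O)cc1O | intermediate
10 | 2,4-dihydroxybenzaldehyde | O=Cc1ccc(O)cc1O | starting material
11 | 2,4-bis(methoxymethoxy)benzaldehyde | O=Cc1ccc(OCOC)cc1OCOC | intermediate
12 | 2'-hydroxy-4',6'-bis(MOM-oxy)-3'-lavandulylacetophenone | C=C(C)[C@H](CC=C(C)C)Cc1c(O)c(C(C)=O)c(OCOC)cc1OCOC | intermediate
13 | MOM-protected 2'-hydroxychalcone | C=C(C)[C@H](CC=C(C)C)Cc1c(O)c(C(=O)/C=C/c2ccc(OCOC)cc2OCOC)c(OCOC)cc1OCOC | intermediate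
14 | tetra-MOM-(2S)-flavanone | C=C(C)[C@H](CC=C(C)C)Cc1c(OCOC)cc(OCOC)c2c1O[C@H](c1ccc(OCOC)cc1OCOC)CC2=O | intermediate
15 | sophoraflavanone G | C=C(C)[C@H](CC=C(C)C)Cc1c(O)cc(O)c2c1O[C@H](c1ccc(O)cc1O)CC2=O | target

**Totals:** 12 steps in total; the longest linear sequence is 11 steps (1→2→3→4→5→6→7→9→12→13→14→15). Step 8 is a parallel branch.

**Three steps most likely to fail**
1. **Step 7 (proposed new coupling).** Homoallyl radical rearrangement, dialkylation, or low conversion of the phenolate EDA complex could give poor yield. Fallback (known chemistry): make the arene electrophile 3-iodo-2-hydroxy-4,6-bis(MOM)acetophenone (NIS on 2-hydroxy-4,6-bis(MOM)acetophenone) and couple it with 7 by Ni-catalysed decarboxylative cross-coupling (Weix/Baran type), then continue from the chalcone step.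
2. **Step 6 (dehydration regioselectivity).** Too much of the 1,1-disubstituted isomer would form. Fallback: esterify 4 and convert its methyl ketone to the thermodynamic enol triflate (Tf2O, hindered pyridine). Then install the second methyl by Fe(acac)3/MeMgBr coupling, hydrolyse, and form the NHPI ester, which bypasses the tertiary-alcohol route.
3. **Step 11 (C2 epimer separation).** The two epimers may be hard to resolve and the yield is capped near 50% per pass. Fallback: skip separation at the protected stage, deprotect the epimer mixture, separate the two sophoraflavanone G epimers by chiral-phase preparative HPLC, and recycle the (2R) epimer by base-mediated ring opening to the chalcone.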